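**Retrosynthetic overview**
1. Target 30 ← diol 29 by acetylation with inversion at C1 (Mitsunobu). 29 ← (Z)-iodo dienol 23 + ethyl glyoxylate 24 in one flask.
2. In that flask C3–C4 is made by acylation of an alkenyllithium tethered through the C1 oxygen (closing a temporary 2H-pyran-3(6H)-one ring). C5–C6 is then made by a carbonyl-ene reaction that closes the only carbocycle, sets C5/C6 and creates the E,E-diene, as in the olefin cyclisation of an acyclic terpenoid chain.
3. Enabling feature: the C1 oxygen lies cis across C2=C3 from C4, so it can carry the C4–C5 unit as a six-membered lactol. C6 bears a C(CH3)=CH unit whose bis-allylic CH2 (skipped diene in the precursor) supplies the ene hydrogen.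
4. 23 ← enal 18 + propyne (asymmetric alkynylation, then trans-hydroalumination/iodination). 18 ← dienyl iodide 9 (from methyl (S)-3-hydroxy-2-methylpropanoate) + C5 allylic bromide 13 (from 3-methylbut-2-en-1-ol) by Negishi coupling.
5. Ring order: transient oxygen heterocycle first, carbocycle second.

Key step: step 15

Remark: ring atoms are numbered as in the name of 30 (C1 acetoxy carbon, C2=C3(CH3), C4 carbonyl, C5 CHOH, C6 CH bearing the side chain); the ligand antipodes in step 13 and in its fallback are assumed to be those that give the 4S carbinol.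

**Fragment 1 (dienyl iodide 9)**

Step 1
Reactants: 1 methyl (S)-3-hydroxy-2-methylpropanoate
Product: 2 methyl (S)-3-[(tert-butyldimethylsilyl)oxy]-2-methylpropanoate
Conditions: t-BuMe2SiCl, imidazole, CH2Cl2, 0 °C → rt
Reagents that add atoms: tert-butyldimethylsilyl chloride CC(C)(C)[Si](C)(C)Cl
Why: Silyl ether formation at the primary alcohol; the stereocentre is not touched.

Step 2
Reactants: 2 methyl (S)-3-[(tert-butyldimethylsilyl)oxy]-2-methylpropanoate
Product: 3 (S)-3-[(tert-butyldimethylsilyl)oxy]-2-methylpropanal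
Conditions: i-Bu2AlH, CH2Cl2, −78 °C
Reagents that add atoms: none
Why: Partial ester reduction stops at the aluminium hemiacetal at −78 °C and should release the aldehyde on work-up without epimerisation.

Step 3
Reactants: 3 (S)-3-[(tert-butyldimethylsilyl)oxy]-2-methylpropanal; 4 (3-methylbutyl)triphenylphosphonium bromide
Product: 6 tert-butyl{[(2R,3Z)-2,6-dimethylhept-3-en-1-yl]oxy}dimethylsilane, via (3-methylbutylidene)triphenylphosphorane 5 (not isolated)
Conditions: NaN(SiMe3)2, THF, −78 °C → rt
Reagents that add atoms: none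
Why: Wittig olefination with a non-stabilised ylide under lithium-free conditions should give the Z alkene by kinetic oxaphosphetane formation.

Step 4
Reactants: 6 tert-butyl{[(2R,3Z)-2,6-dimethylhept-3-en-1-yl]oxy}dimethylsilane
Product: 7 (2R,3Z)-2,6-dimethylhept-3-en-1-ol
Conditions: Bu4NF, THF, 0 °C
Reagents that add atoms: none
Why: Fluoride-induced desilylation.

Step 5
Reactants: 7 (2R,3Z)-2,6-dimethylhept-3-en-1-ol
Product: 8 (2R,3Z)-2,6-dimethylhept-3-enal
Conditions: Dess–Martin periodinane, CH2Cl2, 0 °C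
Reagents that add atoms: none
Why: Dess–Martin oxidation under neutral conditions should give the α-branched β,γ-unsaturated aldehyde without epimerisation or conjugation if it is used at once.

Step 6
Reactants: 8 (2R,3Z)-2,6-dimethylhept-3-enal
Product: 9 (1E,3R,4Z)-1-iodo-3,7-dimethylocta-1,4-diene
Conditions: CrCl2, CHI3, THF, 0 °C
Reagents that add atoms: iodoform IC(I)I
Why: Takai olefination; the geminal dichromium reagent adds to the aldehyde and eliminates to the E iodoalkene under base-free conditions that spare the allylic stereocentre.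

**Fragment 2 (C5 bromide 13)**

Step 7
Reactants: 10 3-methylbut-2-en-1-ol
Product: 11 tert-butyldimethyl[(3-methylbut-2-en-1-yl)oxy]silane
Conditions: t-BuMe2SiCl, imidazole, CH2Cl2, rt
Reagents that add atoms: tert-butyldimethylsilyl chloride CC(C)(C)[Si](C)(C)Cl
Why: Silyl ether formation.

Step 8
Reactants: 11 tert-butyldimethyl[(3-methylbut-2-en-1-yl)oxy]silane
Product: 12 (2E)-4-[(tert-butyldimethylsilyl)oxy]-2-methylbut-2-en-1-ol
Conditions: SeO2 (cat.), t-BuOOH, CH2Cl2, 0 °C → rt
Reagents that add atoms: tert-butyl hydroperoxide CC(C)(C)OO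
Why: Riley allylic oxidation (ene reaction then [2,3]-sigmatropic shift) hydroxylates the E methyl group of the trisubstituted alkene.

Step 9
Reactants: 12 (2E)-4-[(tert-butyldimethylsilyl)oxy]-2-methylbut-2-en-1-ol
Product: 13 {[(2E)-4-bromo-3-methylbut-2-en-1-yl]oxy}(tert-butyl)dimethylsilane
Conditions: CBr4, PPh3, CH2Cl2, 0 °C
Reagents that add atoms: carbon tetrabromide BrC(Br)(Br)Br
Why: Appel bromination of the primary allylic alcohol without allylic transposition.

**Union and key step**

Step 10
Reactants: 9 (1E,3R,4Z)-1-iodo-3,7-dimethylocta-1,4-diene; 13 {[(2E)-4-bromo-3-methylbut-2-en-1-yl]oxy}(tert-butyl)dimethylsilane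
Product: 16 tert-butyldimethyl{[(2E,5E,7R,8Z)-3,7,11-trimethyldodeca-2,5,8-trien-1-yl]oxy}silane, via alkenyllithium 14 (not isolated), via alkenylzinc bromide 15 (not isolated)
Conditions: t-BuLi (2 equiv), Et2O, −78 °C; ZnBr2, THF; 13, Pd(PPh3)4 (cat.), 0 °C → rt
Reagents that add atoms: none
Why: Negishi allyl–alkenyl coupling; the π-allyl from the bromide should couple at its unsubstituted terminus with retention of both alkene geometries to give the skipped diene.

Step 11
Reactants: 16 tert-butyldimethyl{[(2E,5E,7R,8Z)-3,7,11-trimethyldodeca-2,5,8-trien-1-yl]oxy}silane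
Product: 17 (2E,5E,7R,8Z)-3,7,11-trimethyldodeca-2,5,8-trien-1-ol
Conditions: Bu4NF, THF, 0 °C
Reagents that add atoms: none
Why: Fluoride-induced desilylation.

Step 12
Reactants: 17 (2E,5E,7R,8Z)-3,7,11-trimethyldodeca-2,5,8-trien-1-ol
Product: 18 (2E,5E,7R,8Z)-3,7,11-trimethyldodeca-2,5,8-trienal
Conditions: MnO2, CH2Cl2, rt
Reagents that add atoms: none
Why: MnO2 oxidises only the allylic alcohol and should leave the alkene geometries and the skipped diene intact.

Step 13
Reactants: 18 (2E,5E,7R,8Z)-3,7,11-trimethyldodeca-2,5,8-trienal; 19 propyne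
Product: 21 (4S,5E,8E,10R,11Z)-6,10,14-trimethylpentadeca-5,8,11-trien-2-yn-4-ol, via methyl(prop-1-yn-1-yl)zinc 20 (not isolated)
Conditions: ZnMe2, 2,6-bis{[2-(hydroxydiphenylmethyl)pyrrolidin-1-yl]methyl}-4-methylphenol (ProPhenol ligand, cat., antipode for 4S), Ph3PO (cat.), toluene, 0 °C
Reagents that add atoms: none
Why: Catalytic asymmetric alkynylzinc addition to an enal; the dinuclear zinc–ligand complex delivers the alkynyl group to one aldehyde face and so sets C4 (the future ring C1) under catalyst control.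

Step 14
Reactants: 21 (4S,5E,8E,10R,11Z)-6,10,14-trimethylpentadeca-5,8,11-trien-2-yn-4-ol
Product: 23 (2Z,4S,5E,8E,10R,11Z)-2-iodo-6,10,14-trimethylpentadeca-2,5,8,11-tetraen-4-ol, via cyclic alkenylalanate 22 (not isolated)
Conditions: NaAlH2(OCH2CH2OMe)2, THF, 0 °C; I2, −78 °C
Reagents that add atoms: iodine II
Why: Alkoxide-directed trans-hydroalumination puts aluminium on the distal alkyne carbon in a five-membered alanate, and iodinolysis with retention gives the Z iodoalkene with iodine cis to the carbinol carbon.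

Step 15
Reactants: 23 (2Z,4S,5E,8E,10R,11Z)-2-iodo-6,10,14-trimethylpentadeca-2,5,8,11-tetraen-4-ol; 24 ethyl glyoxylate
Product: 29 (4R,5S,6R)-4,6-dihydroxy-2-methyl-5-[(2E,4E,6R,7Z)-6,10-dimethylundeca-2,4,7-trien-2-yl]cyclohex-2-en-1-one, via lithium alkoxide 25 (not isolated), via lithium hemiacetalate 26 (not isolated), via alkenyllithium 27 (not isolated), via pyranone lactolate 28 (not isolated)
Conditions: MeLi, Et2O, −78 °C; 24; t-BuLi (2 equiv), −78 °C; Me2AlCl, toluene, −78 → −20 °C
Reagents that add atoms: none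
Why: Proposed new method: alkoxide 25 adds to the aldehyde of 24 to give hemiacetalate 26, which masks the aldehyde and ties the ester to the C1 oxygen; iodine–lithium exchange then gives the (Z)-alkenyllithium 27, whose 6-exo-trig attack on the ester (a Parham-type cyclisation, the closest known reaction, combined with the known in situ protection of aldehydes as lithium alkoxide adducts) forms C3–C4 and the temporary 2H-pyran-3(6H)-one ring of lactolate 28. Me2AlCl should then open 28 to the aluminium-bound (Z)-keto aldehyde, whose aldehyde carbon attacks C6 of the trisubstituted alkene in a type 1 intramolecular carbonyl-ene reaction (chair six-membered transition state with carbonyl and alkene both exocyclic to the forming carbocycle; closest precedents are the citronellal-to-isopulegol cyclisation and ene reactions of glyoxylates), forming C5–C6 while the bis-allylic hydrogen moves to oxygen and the alkene shifts into conjugation. C5 and C6 should come out trans because the carbonyl oxygen and the exocyclic alkene are both equatorial in the chair, and C6 is set relative to the existing C1 centre by allylic 1,3-strain (C1–H eclipses the alkene and the tethered aldehyde attacks the face anti to the C1 oxygen), which leads to the all-equatorial diol 29. The new C(CH3)=CH bond should be E because the vinyl group on the hydrogen-donating CH2 points away from the ring in the ene transition state, and only this CH2 (trans to C1 on the alkene and doubly allylic) is within reach of the carbonyl oxygen, so the methyl group is not the donor. The step needs exchange to outrun carbonyl addition (the aldehyde is masked and iodine–lithium exchange with t-BuLi at −78 °C is faster than ester attack) and needs the Z alkene to persist, which the cyclic lactolate secures.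

Step 16
Reactants: 29 (4R,5S,6R)-4,6-dihydroxy-2-methyl-5-[(2E,4E,6R,7Z)-6,10-dimethylundeca-2,4,7-trien-2-yl]cyclohex-2-en-1-one
Product: 30 (1S,5R,6R)-5-hydroxy-3-methyl-4-oxo-6-[(2E,4E,6R,7Z)-6,10-dimethylundeca-2,4,7-trien-2-yl]cyclohex-2-en-1-yl acetate
Conditions: AcOH, PPh3, i-PrO2CN=NCO2i-Pr, THF, 0 °C (betaine pre-formed)
Reagents that add atoms: acetic acid CC(=O)O
Why: Mitsunobu reaction; acetate displaces the activated allylic C1 hydroxyl by SN2 with inversion, which turns the 1,6-trans diol into the 1,6-cis acetate, while the hydrogen-bonded and more hindered α-ketol hydroxyl at C5 should react much more slowly.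

**Compound list**
1 | methyl (S)-3-hydroxy-2-methylpropanoate | OC[C@H](C)C(=O)OC | starting material
2 | methyl (S)-3-[(tert-butyldimethylsilyl)oxy]-2-methylpropanoate | CC(C)(C)[Si](C)(C)OC[C@H](C)C(=O)OC | intermediate
3 | (S)-3-[(tert-butyldimethylsilyl)oxy]-2-methylpropanal | CC(C)(C)[Si](C)(C)OC[C@H](C)C=O | intermediate
4 | (3-methylbutyl)triphenylphosphonium bromide | CC(C)CC[P+](c1ccccc1)(c1ccccc1)c1ccccc1.[Br-] | starting material
5 | (3-methylbutylidene)triphenylphosphorane | CC(C)CC=P(c1ccccc1)(c1ccccc1)c1ccccc1 | intermediate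
6 | tert-butyl{[(2R,3Z)-2,6-dimethylhept-3-en-1-yl]oxy}dimethylsilane | CC(C)(C)[Si](C)(C)OC[C@H](C)/C=C\CC(C)C | intermediate
7 | (2R,3Z)-2,6-dimethylhept-3-en-1-ol | OC[C@H](C)/C=C\CC(C)C | intermediate
8 | (2R,3Z)-2,6-dimethylhept-3-enal | O=C[C@H](C)/C=C\CC(C)C | intermediate
9 | (1E,3R,4Z)-1-iodo-3,7-dimethylocta-1,4-diene | I/C=C/[C@H](C)/C=C\CC(C)C | intermediate
10 | 3-methylbut-2-en-1-ol | CC(C)=CCO | starting material
11 | tert-butyldimethyl[(3-methylbut-2-en-1-yl)oxy]silane | CC(C)=CCO[Si](C)(C)C(C)(C)C | intermediate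
12 | (2E)-4-[(tert-butyldimethylsilyl)oxy]-2-methylbut-2-en-1-ol | CC(C)(C)[Si](C)(C)OC/C=C(C)/CO | intermediate
13 | {[(2E)-4-bromo-3-methylbut-2-en-1-yl]oxy}(tert-butyl)dimethylsilane | CC(C)(C)[Si](C)(C)OC/C=C(C)/CBr | intermediate
14 | alkenyllithium from 9 (iodine replaced by lithium, E geometry kept) | [Li]/C=C/[C@H](C)/C=C\CC(C)C | intermediate
15 | alkenylzinc bromide from 14 (lithium replaced by ZnBr) | Br[Zn]/C=C/[C@H](C)/C=C\CC(C)C | intermediate
16 | tert-butyldimethyl{[(2E,5E,7R,8Z)-3,7,11-trimethyldodeca-2,5,8-trien-1-yl]oxy}silane | CC(C)(C)[Si](C)(C)OC/C=C(C)/C/C=C/[C@H](C)/C=C\CC(C)C | intermediate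
17 | (2E,5E,7R,8Z)-3,7,11-trimethyldodeca-2,5,8-trien-1-ol | OC/C=C(C)/C/C=C/[C@H](C)/C=C\CC(C)C | intermediate
18 | (2E,5E,7R,8Z)-3,7,11-trimethyldodeca-2,5,8-trienal | O=C/C=C(C)/C/C=C/[C@H](C)/C=C\CC(C)C | intermediate
19 | propyne | CC#C | starting material
20 | methyl(prop-1-yn-1-yl)zinc | CC#C[Zn]C | intermediate
21 | (4S,5E,8E,10R,11Z)-6,10,14-trimethylpentadeca-5,8,11-trien-2-yn-4-ol | CC#C[C@@H](O)/C=C(C)/C/C=C/[C@H](C)/C=C\CC(C)C | intermediate
22 | sodium bis(2-methoxyethoxy)alanate of 21 with a five-membered O–Al–C ring (Al on the methyl-bearing alkene carbon, cis to the carbinol carbon) | [Na+].COCCO[Al-]1(OCCOC)O[C@@H](/C=C(C)/C/C=C/[C@H](C)/C=C\CC(C)C)C=C1C | intermediate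
23 | (2Z,4S,5E,8E,10R,11Z)-2-iodo-6,10,14-trimethylpentadeca-2,5,8,11-tetraen-4-ol | C/C(I)=C/[C@@H](O)/C=C(C)/C/C=C/[C@H](C)/C=C\CC(C)C | intermediate
24 | ethyl glyoxylate (ethyl 2-oxoacetate) | CCOC(=O)C=O | starting material
25 | lithium alkoxide of 23 | [Li+].C/C(I)=C/[C@@H]([O-])/C=C(C)/C/C=C/[C@H](C)/C=C\CC(C)C | intermediate
26 | lithium hemiacetalate: ethyl 2-oxido-2-(alkoxy)acetate in which the alkoxy group is that of 23 (hemiacetal carbon unassigned) | [Li+].C/C(I)=C/[C@@H](OC([O-])C(=O)OCC)/C=C(C)/C/C=C/[C@H](C)/C=C\CC(C)C | intermediate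
27 | alkenyllithium of 26 (iodine replaced by lithium, Z geometry kept) | [Li+].C/C([Li])=C/[C@@H](OC([O-])C(=O)OCC)/C=C(C)/C/C=C/[C@H](C)/C=C\CC(C)C | intermediate
28 | lithium (6S)-4-methyl-3-oxo-6-[(1E,4E,6R,7Z)-2,6,10-trimethylundeca-1,4,7-trien-1-yl]-3,6-dihydro-2H-pyran-2-olate | [Li+].[O-]C1O[C@@H](/C=C(C)/C/C=C/[C@H](C)/C=C\CC(C)C)C=C(C)C1=O | intermediate
29 | (4R,5S,6R)-4,6-dihydroxy-2-methyl-5-[(2E,4E,6R,7Z)-6,10-dimethylundeca-2,4,7-trien-2-yl]cyclohex-2-en-1-one | O[C@@H]1C=C(C)C(=O)[C@H](O)[C@H]1/C(C)=C/C=C/[C@H](C)/C=C\CC(C)C | intermediate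
30 | (1S,5R,6R)-5-hydroxy-3-methyl-4-oxo-6-[(2E,4E,6R,7Z)-6,10-dimethylundeca-2,4,7-trien-2-yl]cyclohex-2-en-1-yl acetate | CC(=O)O[C@H]1C=C(C)C(=O)[C@H](O)[C@H]1/C(C)=C/C=C/[C@H](C)/C=C\CC(C)C | target

**Step count and risks**
Total steps: 16. Longest linear sequence: 13 (steps 1–6 and 10–16, from 1 to 30).

Steps most likely to fail:

1. Step 15 (proposed new method). The hemiacetalate may revert, so that t-BuLi adds to free carbonyl groups; the ring-opened hydroxy enone may dehydrate to an aromatic furan before the ene step; or facial control in the ene step may erode. Fallback with known reactions, from 23: silylation (Et3SiCl, imidazole) gives the triethylsilyl ether F1. Iodine–lithium exchange (t-BuLi, −78 °C), single addition to MeO(Me)NCOCON(Me)OMe, reduction of the remaining amide in the same flask with i-Bu2AlH and aqueous work-up should give the (Z)-keto aldehyde F2. Me2AlCl in CH2Cl2 at −78 °C should close the ring by the same ene reaction to the ring silyl ether F3. AcOH/THF/H2O removes the silyl group and the route is rejoined at 29.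

2. Step 16. Chemoselectivity may be lost through activation of the C5 hydroxyl, or the activated allylic alcohol may eliminate. Fallback from 23 by way of F1, F2 and F3 as above: t-BuMe2SiOSO2CF3/2,6-lutidine gives the C5 tert-butyldimethylsilyl ether F4. Selective methanolysis of the allylic triethylsilyl ether (pyridinium p-toluenesulfonate, MeOH) gives the C1 alcohol F5. Mitsunobu acetylation gives the C5-silylated acetate F6, and HF·pyridine in THF returns the route at 30.

3. Step 13. The β,β-disubstituted enal may add slowly or with poor facial selectivity. Fallback from 18: CH3C≡CMgBr in THF gives the C4-epimeric propargylic alcohols F7. MnO2 gives the alkynone F8. Asymmetric transfer hydrogenation (RuCl(TsDPEN)(p-cymene), i-PrOH) reduces only the ketone and returns the route at 21.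

Further compounds
F1 | step 15 | triethylsilyl ether of 23 | C/C(I)=C/[C@@H](O[Si](CC)(CC)CC)/C=C(C)/C/C=C/[C@H](C)/C=C\CC(C)C
F2 | step 15 | (3Z,5S,6E,9E,11R,12Z)-3,7,11,15-tetramethyl-2-oxo-5-[(triethylsilyl)oxy]hexadeca-3,6,9,12-tetraenal | O=CC(=O)/C(C)=C\[C@@H](O[Si](CC)(CC)CC)/C=C(C)/C/C=C/[C@H](C)/C=C\CC(C)C
F3 | step 15 | C4 triethylsilyl ether of 29 (C6 hydroxyl free) | CC[Si](CC)(CC)O[C@@H]1C=C(C)C(=O)[C@H](O)[C@H]1/C(C)=C/C=C/[C@H](C)/C=C\CC(C)C
F4 | step 16 | bis-silyl ether of 29 (triethylsilyl on the allylic oxygen, tert-butyldimethylsilyl on the α-ketol oxygen) | CC[Si](CC)(CC)O[C@@H]1C=C(C)C(=O)[C@H](O[Si](C)(C)C(C)(C)C)[C@H]1/C(C)=C/C=C/[C@H](C)/C=C\CC(C)C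
F5 | step 16 | 29 with the α-ketol oxygen as tert-butyldimethylsilyl ether and the allylic hydroxyl free | O[C@@H]1C=C(C)C(=O)[C@H](O[Si](C)(C)C(C)(C)C)[C@H]1/C(C)=C/C=C/[C@H](C)/C=C\CC(C)C
F6 | step 16 | tert-butyldimethylsilyl ether of 30 | CC(=O)O[C@H]1C=C(C)C(=O)[C@H](O[Si](C)(C)C(C)(C)C)[C@H]1/C(C)=C/C=C/[C@H](C)/C=C\CC(C)C
F7 | step 13 | (5E,8E,10R,11Z)-6,10,14-trimethylpentadeca-5,8,11-trien-2-yn-4-ol, both C4 epimers | CC#CC(O)/C=C(C)/C/C=C/[C@H](C)/C=C\CC(C)C
F8 | step 13 | (5E,8E,10R,11Z)-6,10,14-trimethylpentadeca-5,8,11-trien-2-yn-4-one | CC#CC(=O)/C=C(C)/C/C=C/[C@H](C)/C=C\CC(C)C
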